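## Retrosynthetic overview

- **C3–O ester and C2–OH:** both come from one trans-diaxial opening of a 2α,3α-epoxide by the free (2E,4E,6S)-dienoic acid. The epoxide comes from a Δ2 alkene.
- **Δ2 alkene:** it is revealed by Rh-catalysed removal of a formyl group. Acrolein therefore acts as an enantioselective "acetylene" dienophile.
- **Ring B (formed second), key bond C5–C6:** a 2,3-dioxobutyl radical adds to a tetrasubstituted silyl enol ether and creates the quaternary carbon. A C9=C10 aldol condensation then closes the ring at the diosphenol oxidation level.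
- **Ring A (formed first):** a catalytic asymmetric Diels–Alder reaction of a 2-silyloxy-3-methylpenta-1,3-diene with acrolein sets C4 and delivers the regiodefined C5=C10 enol ether.
- **Side chain:** (S)-2-methylbutanol is oxidised to the aldehyde, extended by a vinylogous Horner–Wadsworth–Emmons reaction and saponified.

Assumption: the five carbon building blocks marked as starting materials are catalogue chemicals. Eremophilane numbering is used throughout (ring A = C1–C5 and C10, ring B = C5–C10, C14 = methyl on C5, C15 = methyl on C4, β = the face that carries both methyl groups).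

## Route

Step 1
Reactants: 1 (E)-3-methylpent-3-en-2-one
Product: 2 (3E)-3-methyl-2-(triisopropylsilyloxy)penta-1,3-diene
Conditions: TIPSOTf (1.1 equiv), Et3N (1.5 equiv), CH2Cl2, 0 °C to rt
Reagents that add atoms: triisopropylsilyl triflate, CC(C)[Si](C(C)C)(C(C)C)OS(=O)(=O)C(F)(F)F
Why: Soft enolisation (silyl enol ether formation) O-silylates the enone and removes the most acidic α′-CH3 proton, which gives the cross-conjugated 2-silyloxy diene, leaves the E-alkene intact so that C15 sits "outside" in the s-cis diene, and forms no stereocentre.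

Step 2
Reactants: 2 (3E)-3-methyl-2-(triisopropylsilyloxy)penta-1,3-diene; 3 acrolein
Product: 4 (1S,2S)-2,3-dimethyl-4-(triisopropylsilyloxy)cyclohex-3-ene-1-carbaldehyde
Conditions: o-tolyl diphenylprolinol-derived oxazaborolidinium triflimide (10 mol %, the antipode that leaves the Cα-Re face of bound acrolein open), CH2Cl2, −78 °C
Reagents that add atoms: none
Why: In this catalytic enantioselective Diels–Alder reaction the 2-silyloxy group and the terminal methyl group both steer the formyl-bearing carbon to C3, the endo transition state places CHO cis to C15, and the chiral Lewis acid blocks one face of acrolein so that C4 is set as in the target and the tetrasubstituted C5=C10 enol ether is formed regiospecifically.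

Step 3
Reactants: 4 (1S,2S)-2,3-dimethyl-4-(triisopropylsilyloxy)cyclohex-3-ene-1-carbaldehyde; 5 1-bromobutane-2,3-dione
Product: 7 (1S,2R,8aS)-7-hydroxy-1,8a-dimethyl-6-oxo-1,2,3,4,6,8a-hexahydronaphthalene-2-carbaldehyde, via triketone aldehyde 6 (not isolated)
Conditions: fac-Ir(ppy)3 (1 mol %), NaHCO3 (1.5 equiv), MeCN, blue LEDs, rt; filter; pTsOH·H2O (10 mol %), PhMe, 45 °C
Reagents that add atoms: none
Why: Proposed new method: single-electron reduction of 5 gives the electrophilic 2,3-dioxobutyl radical, which is polarity-matched to the electron-rich C5 terminus of the enol ether and attacks anti to the pseudoaxial C15 methyl (forming C5–C6 and the quaternary centre with C14 cis to C15), the α-silyloxy radical is then oxidised to an oxocarbenium ion that loses silicon, and mild acid closes ring B by aldol condensation of C9 onto C10, enolises the 1,2-dione to the diosphenol and epimerises the soon-deleted C3 formyl group to the equatorial position; the closest known reaction types are the photoredox α-alkylation of silyl enol ethers with α-bromo ketones and the Robinson-type cyclodehydration.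

Step 4
Reactants: 7 (1S,2R,8aS)-7-hydroxy-1,8a-dimethyl-6-oxo-1,2,3,4,6,8a-hexahydronaphthalene-2-carbaldehyde
Product: 8 (4aS,5S)-3-hydroxy-4a,5-dimethyl-5,8-dihydronaphthalen-2(4aH)-one
Conditions: [Rh(cod)OMe]2 (2 mol %), Xantphos (4 mol %), 3-MeOC6H4CO2H (5 mol %), norbornadiene (3 equiv), THF, 80 °C
Reagents that add atoms: none
Why: In this Rh-catalysed transfer hydroformylation (dehydroformylation), formyl C–H insertion, decarbonylation and syn β-hydride elimination towards the open C2–H (rather than the tertiary C4–H next to the quaternary carbon) release the Δ2 alkene, and strained norbornadiene takes up H and CHO irreversibly so that no Rh–H remains to move the alkene into conjugation, while C4 and C5 are untouched.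

Step 5
Reactants: 8 (4aS,5S)-3-hydroxy-4a,5-dimethyl-5,8-dihydronaphthalen-2(4aH)-one
Product: 9 (2R,3S,4R,5S)-2,3-epoxy-7-hydroxy-11,12,13-trinoreremophila-6,9-dien-8-one (epoxide on the α face)
Conditions: dimethyldioxirane (1.05 equiv), acetone, −20 °C
Reagents that add atoms: dimethyldioxirane, CC1(C)OO1
Why: Electrophilic epoxidation selects the only unconjugated, electron-rich alkene and approaches from the α face because the axial C14 methyl (1,3 to C3) and the C15 methyl shield the β face, which sets C2 and C3 under neutral conditions that spare the diosphenol and the acidic C1 methylene.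

Step 6
Reactants: 10 methyl (E)-4-bromobut-2-enoate
Product: 11 methyl (E)-4-(diethoxyphosphoryl)but-2-enoate
Conditions: P(OEt)3 (1.1 equiv), neat, 120 °C, EtBr distilled off
Reagents that add atoms: triethyl phosphite, CCOP(OCC)OCC
Why: In the Michaelis–Arbuzov reaction phosphorus attacks the allylic bromide by SN2 and bromide then dealkylates the phosphonium ion, with the E-alkene retained.

Step 7
Reactants: 12 (S)-2-methylbutan-1-ol; 11 methyl (E)-4-(diethoxyphosphoryl)but-2-enoate
Product: 14 methyl (2E,4E,6S)-6-methylocta-2,4-dienoate, via (S)-2-methylbutanal 13 (not isolated)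
Conditions: TEMPO (1 mol %), KBr, aq NaOCl, CH2Cl2, 0 °C; dried solution added to 11/LiHMDS, THF, −78 to 0 °C
Reagents that add atoms: none
Why: TEMPO/bleach (Anelli) oxidation gives the volatile, epimerisable aldehyde, which the preformed stabilised anion consumes cold in a vinylogous Horner–Wadsworth–Emmons olefination that forms the 4E alkene (2E retained) without touching the stereocentre carried in from 12.

Step 8
Reactants: 14 methyl (2E,4E,6S)-6-methylocta-2,4-dienoate
Product: 15 (2E,4E,6S)-6-methylocta-2,4-dienoic acid
Conditions: LiOH, THF/MeOH/H2O, rt; then 1 M HCl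
Reagents that add atoms: lithium hydroxide, [Li+].[OH-]
Why: Saponification (BAc2 ester hydrolysis) affects neither the conjugated E,E-diene nor the remote stereocentre.

Step 9
Reactants: 9 (2R,3S,4R,5S)-2,3-epoxy-7-hydroxy-11,12,13-trinoreremophila-6,9-dien-8-one; 15 (2E,4E,6S)-6-methylocta-2,4-dienoic acid
Product: 16 Septeremophilane G, (1R,2R,3R,8aS)-3,7-dihydroxy-1,8a-dimethyl-6-oxo-1,2,3,4,6,8a-hexahydronaphthalen-2-yl (2E,4E,6S)-6-methylocta-2,4-dienoate
Conditions: 15 (2 equiv), Sc(OTf)3 (5 mol %), CH2Cl2, 0 °C to rt
Reagents that add atoms: none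
Why: Lewis-acid-catalysed acidolysis of the epoxide follows the Fürst–Plattner rule, so the acid attacks C3 axially from the β face with inversion (C3 also carries positive charge better than C2, which lies β to the electron-poor dienone), and this gives the trans-diaxial 3β-ester/2α-alcohol directly, differentiates the two oxygens without protecting groups and never acylates the diosphenol.

## Compound list

1 | (E)-3-methylpent-3-en-2-one | C/C=C(\C)C(C)=O | starting material
2 | (3E)-3-methyl-2-(triisopropylsilyloxy)penta-1,3-diene | C/C=C(\C)C(=C)O[Si](C(C)C)(C(C)C)C(C)C | intermediate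
3 | acrolein (prop-2-enal) | C=CC=O | starting material
4 | (1S,2S)-2,3-dimethyl-4-(triisopropylsilyloxy)cyclohex-3-ene-1-carbaldehyde | O=C[C@H]1CCC(O[Si](C(C)C)(C(C)C)C(C)C)=C(C)[C@H]1C | intermediate
5 | 1-bromobutane-2,3-dione | CC(=O)C(=O)CBr | starting material
6 | (1S,2S,3R)-3-(2,3-dioxobutyl)-2,3-dimethyl-4-oxocyclohexane-1-carbaldehyde (triketone aldehyde) | O=C[C@H]1CCC(=O)[C@](C)(CC(=O)C(C)=O)[C@H]1C | intermediate
7 | (1S,2R,8aS)-7-hydroxy-1,8a-dimethyl-6-oxo-1,2,3,4,6,8a-hexahydronaphthalene-2-carbaldehyde | O=C[C@@H]1CCC2=CC(=O)C(O)=C[C@]2(C)[C@H]1C | intermediate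
8 | (4aS,5S)-3-hydroxy-4a,5-dimethyl-5,8-dihydronaphthalen-2(4aH)-one | C1=CCC2=CC(=O)C(O)=C[C@]2(C)[C@H]1C | intermediate
9 | (2R,3S,4R,5S)-2,3-epoxy-7-hydroxy-11,12,13-trinoreremophila-6,9-dien-8-one (α-epoxide) | O1[C@@H]2[C@H]1CC3=CC(=O)C(O)=C[C@]3(C)[C@H]2C | intermediate
10 | methyl (E)-4-bromobut-2-enoate | COC(=O)/C=C/CBr | starting material
11 | methyl (E)-4-(diethoxyphosphoryl)but-2-enoate | CCOP(=O)(OCC)C/C=C/C(=O)OC | intermediate
12 | (S)-2-methylbutan-1-ol | CC[C@H](C)CO | starting material
13 | (S)-2-methylbutanal | CC[C@H](C)C=O | intermediate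
14 | methyl (2E,4E,6S)-6-methylocta-2,4-dienoate | CC[C@H](C)/C=C/C=C/C(=O)OC | intermediate
15 | (2E,4E,6S)-6-methylocta-2,4-dienoic acid | CC[C@H](C)/C=C/C=C/C(=O)O | intermediate
16 | Septeremophilane G | CC[C@H](C)/C=C/C=C/C(=O)O[C@H]1[C@H](O)CC2=CC(=O)C(O)=C[C@]2(C)[C@H]1C | target

## Step count

- **Total step count:** 9.
- **Longest linear sequence:** 6 steps (1 → 2 → 4 → 7 → 8 → 9 → 16, that is steps 1–5 and 9).

## Steps most likely to fail, with fallbacks

**Step 3 (radical annulation).** An intermolecular radical must build a quaternary carbon next to a tertiary one. Hydrogen abstraction from the formyl or allylic C–H bonds, simple reduction of 5, and acid-induced dienone–phenol rearrangement can all compete. The fallback inverts the roles of the two partners; it sets out from 4 and comes back at 6, which is cyclised to 7 as before.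

- NBS in THF at −78 °C converts 4 into the tertiary α-bromo ketone (1S,2S,3R)-3-bromo-2,3-dimethyl-4-oxocyclohexane-1-carbaldehyde F1.
- Butane-2,3-dione is silylated (TMSCl, Et3N) to 3-(trimethylsilyloxy)but-3-en-2-one F2.
- Et3B/air or photoredox initiation then makes the ring-centred tertiary α-keto radical from F1.
- This radical adds anti to C15 to the unhindered CH2 terminus of F2. Bromine transfer and loss of the silyl bromide give 6.

**Step 4 (dehydroformylation).** β-Hydride elimination could also go towards C4–H. The chelating diosphenol may slow the rhodium catalyst, and the skipped diene may slip into conjugation. The fallback moves the C–C cleavage to the monocyclic stage; it sets out from 6, isolated after the light-driven half of step 3, and comes back at 8.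

- In 6 the formyl group is still cis to C15, so only C2–H is syn to rhodium.
- The same Rh/norbornadiene system therefore gives only (5S,6R)-6-(2,3-dioxobutyl)-5,6-dimethylcyclohex-3-en-1-one F3.
- Ring B is then closed under buffered enamine conditions (pyrrolidinium acetate, CH2Cl2, rt). These engage the side-chain methyl ketone rather than the hindered ring ketone and give 8.

**Step 9 (epoxide opening by the acid).** The axial attack at C3 is hindered by C14 and C15. Meinwald rearrangement or vinylogous opening to the conjugated trienone may win. The fallback separates C–O bond cleavage from acylation; it sets out from 9 and comes back at 16.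

- Aqueous HClO4 in THF opens 9 to the trans-diaxial diol (2R,3R,4R,5S)-2,3,7-trihydroxy-11,12,13-trinoreremophila-6,9-dien-8-one F4.
- TESCl/imidazole (2.1 equiv) caps the enolic C7–OH and the less hindered C2–OH to give the 2,7-bis(triethylsilyl) ether F5.
- Yamaguchi esterification with 15 acylates the remaining C3–OH to give the 3-O-dienoyl bis(triethylsilyl) ether F6.
- HF·pyridine removes both silyl groups to give 16.

## Further compounds

F1 | step 3 | (1S,2S,3R)-3-bromo-2,3-dimethyl-4-oxocyclohexane-1-carbaldehyde | O=C[C@H]1CCC(=O)[C@](C)(Br)[C@H]1C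
F2 | step 3 | 3-(trimethylsilyloxy)but-3-en-2-one | CC(=O)C(=C)O[Si](C)(C)C
F3 | step 4 | (5S,6R)-6-(2,3-dioxobutyl)-5,6-dimethylcyclohex-3-en-1-one | C1=CCC(=O)[C@](C)(CC(=O)C(C)=O)[C@H]1C
F4 | step 9 | (2R,3R,4R,5S)-2,3,7-trihydroxy-11,12,13-trinoreremophila-6,9-dien-8-one | O[C@H]1[C@H](O)CC2=CC(=O)C(O)=C[C@]2(C)[C@H]1C
F5 | step 9 | 2,7-bis(triethylsilyl) ether of F4 | O[C@H]1[C@H](O[Si](CC)(CC)CC)CC2=CC(=O)C(O[Si](CC)(CC)CC)=C[C@]2(C)[C@H]1C
F6 | step 9 | 3-O-[(2E,4E,6S)-6-methylocta-2,4-dienoyl] 2,7-bis(triethylsilyl) ether | CC[C@H](C)/C=C/C=C/C(=O)O[C@H]1[C@H](O[Si](CC)(CC)CC)CC2=CC(=O)C(O[Si](CC)(CC)CC)=C[C@]2(C)[C@H]1C
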